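(The numbers in the tables were computed for substances that don't exist; noise was put on by code.)

In the first hours of the alder run the starting material falls quickly, and if you treat that fall as a pseudo-first-order loss you can read a mean constant where 5.7% remains at 6.00 h: κ = 0.477 h⁻¹. The elm run, with half the activator, reads 0.226 h⁻¹ in the same way, so in these two readings κ goes with the activator.

| flask | starting material | activator | remark | time |
|---|---|---|---|---|
| alder | 0.13 M | 0.143 M | run made earlier |  |
| larch | 0.087 M | 0.143 M | run made earlier |  |
| birch | 0.20 M | 0.143 M | run made earlier |  |
| elm | 0.13 M | 0.071 M | run made earlier |  |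
| alpha | 0.13 M | 0.143 M | everything together at the start | 30 h |
| delta | 0.13 M (fed, over 12 h) | 0.143 M | all else is in the flask from the start; the feed brings no volume worth counting | 30 h |
| gamma | 0.13 M | 0.143 M (in portions, 4, over 12 h) | first portion at the start, last at 12 h | 30 h |
| epsilon | 0.13 M (fed, over 80 min) | 0.143 M | all else is in the flask from the start; the feed brings no volume worth counting | 30 h |
| theta | 0.13 M | 0.143 M (fed, over 12 h) | all else is in the flask from the start; the feed brings no volume worth counting | 30 h |

| run | time / h | ring / % | starting material / % |
|---|---|---|---|
| alder | 6.00 | 10.6 | 5.7 |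
| alder | 12.0 | 16.3 | 1.5 |
| alder | 20.0 | 18.0 | 0 |
| alder | 25.0 | 19.0 | 0.5 |
| alder | 30.0 | 19.6 | 0.6 |
| larch | 2.50 | 7.3 | 23.4 |
| larch | 8.00 | 19.2 | 1.7 |
| larch | 15.0 | 24.7 | 0 |
| larch | 20.0 | 26.4 | 0.7 |
| larch | 30.0 | 27.4 | 0 |
| birch | 2.50 | 3.8 | 26.8 |
| birch | 5.00 | 5.9 | 10.8 |
| birch | 8.00 | 6.9 | 5.9 |
| birch | 15.0 | 9.7 | 1.9 |
| birch | 30.0 | 11.4 | 0.9 |
| elm | 6.00 | 4.7 | 25.8 |
| elm | 12.0 | 7.3 | 12.7 |
| elm | 20.0 | 9.1 | 10.0 |
| elm | 25.0 | 9.7 | 8.6 |
| elm | 30.0 | 10.3 | 7.5 |

(each reading ± 0.5 percentage points)



1. the flask that comes out highest in amount of ring, in percent of the starting material charged, or "all alike" when all lie within 1.5 percentage points (alpha / delta / gamma / epsilon / theta / all alike)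
2. ring at the end, in percent of the starting material charged, alpha
3. ring at the end, in percent of the starting material charged, delta
4. ring at the end, in percent of the starting material charged, gamma
5. ring at the end, in percent of the starting material charged, epsilon
6. ring at the end, in percent of the starting material charged, theta

Starting material is the limiting reagent, at 0.13 M against 0.143 M of activator, so write its balance under a feed: c(starting material) changes by the feed rate minus κ times c(starting material). The feed time over the lifetime of starting material, which is the inverse of κ, comes to 5.73 for delta; call this ratio the dose number. You can solve two extremes in your head, with κ held. Far below one, the feed ends before much has reacted and the flask is a batch, which alder already shows, with ring at 19.6%. Far above one, loss catches up with feed and c(starting material) stands at the charge over the dose number, here 0.0227 M.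

Delta lies towards the second extreme, its feed lasting longer than that lifetime, while epsilon, at 0.637, lies towards the first, so I put epsilon beside alpha at about 19.6%. The batches show what a low level is worth: at equal activator, final ring is higher in larch, at 27.4%, than in birch, at 11.4%, and larch has the smaller charge. Delta's reckoned level is lower than larch's charge, so I set delta near larch's figure, but no higher, since delta's feed runs to 12 h and larch's ring was still rising from 24.7% at 15.0 h. Slow activator lowers κ instead, as less activator did in elm, whose final ring is lower than alder's, so I put gamma and theta under alder's figure.

The forecast names delta as highest, on the ground that “Slow starting-material feed keeps free starting material low”, with alpha 20%, delta 24.5%, gamma 15.5%, epsilon 20.5% and theta 15%, its delta being lower than my figure.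

The flasks give alpha 20.0%, delta 27.2%, gamma 17.9%, epsilon 20.3% and theta 18.7%, so delta is highest.

    starting material + activated form → open dimer (k = 0.930 M⁻¹ h⁻¹)
    starting material + activator → activated form (k = 2.90 M⁻¹ h⁻¹)
    starting material + activated form → side product (k = 17.0 M⁻¹ h⁻¹)
    activated form → ring (k = 0.200 h⁻¹)
    starting material ⇌ dormant form (K = 0.540, k = 0.0380 h⁻¹)

At the end of delta's feed, at 12.0 h, starting material stood at 18.1% of the charge, where the dose number gave 17.5%. At that amount in delta the half-life of activated form by the step to side product alone is 1.73 h, against 0.31 h in alpha at the charged amounts, and closure to ring has a half-life of 3.47 h. Epsilon, with its dose number of 0.637, still held 69.8% of starting material when its feed ended at 1.33 h, and it finished with 20.3% of ring.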